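**Assumptions.** The target is the all-trans (2S,3S,4S,5S) isomer; I checked this from the SMILES. The 3,4-dimethoxyphenyl ring comes from the aldehyde and the 3,4,5-trimethoxyphenyl ring is added late. Simple reagents (MeI, H2O2, Et3SiH) are not numbered, only building blocks and intermediates.

## Retrosynthesis
- The THF ring is made last by Et3SiH/BF3 reduction of the oxocarbenium ion from lactol **8**. This sets the C(Ar) centre trans to the neighbouring methyl.
- Lactol **8** comes from ArLi addition to the trans-3,4-dimethyl-5-aryl lactone **6**. Lactone **6** comes from α-methylation of **5**, anti to the 4-methyl group.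
- Lactone **5** comes from oxidative lactonisation of diol **4**, which comes from hydroboration of the anti homoallylic alcohol **3**.
- Alcohol **3** comes from asymmetric (E)-crotylboration of veratraldehyde **1**.
- Order of ring formation: γ-lactone (Step 3), then THF (Step 6). Stereocentres are set in Steps 1, 4 and 6.

## Route

**Step 1**
Reactants: **1** 3,4-dimethoxybenzaldehyde; **2** (E)-crotyl-B(Ipc)2
Product: **3** (1S,2S)-1-(3,4-dimethoxyphenyl)-2-methylbut-3-en-1-ol
Conditions: **2** (made in situ from trans-2-butene, n-BuLi/KOtBu, (−)-Ipc2BOMe, BF3·OEt2), THF, −78 °C; then NaOH, H2O2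
Reagents that add atoms: **2**, C/C=C/CB(C1CC2CC(C2(C)C)C1C)C1CC2CC(C2(C)C)C1C (Ipc = isopinocampheyl from (+)-α-pinene; it delivers the crotyl group C4H7)
Why: Brown asymmetric crotylboration goes through a chair Zimmerman–Traxler transition state. The E-crotyl group gives the anti diastereomer, and the pinene-derived reagent sets the (S)-carbinol by Si-face attack.

**Step 2**
Reactants: **3**
Product: **4** (1S,2S)-1-(3,4-dimethoxyphenyl)-2-methylbutane-1,4-diol
Conditions: 9-BBN (2.5 equiv), THF, 0 °C to rt; then NaOH, H2O2, 0 °C
Reagents that add atoms: hydrogen peroxide, OO (supplies the new O)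
Why: Hydroboration–oxidation is anti-Markovnikov at the terminal alkene and leaves both stereocentres untouched. The extra 9-BBN covers the free OH.

**Step 3**
Reactants: **4**
Product: **5** (4S,5S)-5-(3,4-dimethoxyphenyl)-4-methyloxolan-2-one
Conditions: TEMPO (10 mol%), PhI(OAc)2, CH2Cl2/H2O, rt
Reagents that add atoms: none
Why: TEMPO/BAIB oxidises the unhindered primary alcohol to the lactol and then the lactone. The hindered benzylic secondary alcohol is untouched, and no stereocentre is altered.

**Step 4**
Reactants: **5**
Product: **6** (3S,4S,5S)-5-(3,4-dimethoxyphenyl)-3,4-dimethyloxolan-2-one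
Conditions: LDA, THF, −78 °C; then MeI, −78 to −40 °C
Reagents that add atoms: iodomethane (MeI), CI
Why: Lactone enolate alkylation is substrate-controlled. MeI approaches anti to the adjacent 4-methyl group, giving the 3,4-trans lactone, which is also the thermodynamically preferred isomer.

**Step 5**
Reactants: **6**; **7** 5-bromo-1,2,3-trimethoxybenzene
Product: **8** (3S,4S,5S)-5-(3,4-dimethoxyphenyl)-3,4-dimethyl-2-(3,4,5-trimethoxyphenyl)oxolan-2-ol (anomeric lactol mixture)
Conditions: **7**, n-BuLi, THF, −78 °C (gives the aryllithium); add **6**, −78 °C; quench with NH4Cl at −78 °C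
Reagents that add atoms: 3,4,5-trimethoxyphenyllithium, COc1cc([Li])cc(OC)c1OC (from **7** and n-BuLi, CCCC[Li])
Why: Aryllithium addition to the lactone stops at the stable tetrahedral lactol, so there is no over-addition at −78 °C. The anomeric centre is lost in the next step, so its configuration does not matter.

**Step 6**
Reactants: **8**
Product: **9** 5-methoxygalbelgin, COc1ccc([C@H]2O[C@H](c3cc(OC)c(OC)c(OC)c3)[C@@H](C)[C@@H]2C)cc1OC
Conditions: Et3SiH, BF3·OEt2, CH2Cl2, −78 to −20 °C
Reagents that add atoms: none (Et3SiH, CC[SiH](CC)CC, supplies only H)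
Why: BF3 ionises the lactol to a 2-aryl oxocarbenium ion. Ionic hydrogenation then delivers hydride to give the 2,3-trans, all-trans tetrahydrofuran, which is the sterically preferred and thermodynamically favoured isomer.

## Compound list
1 | 3,4-dimethoxybenzaldehyde (veratraldehyde) | COc1ccc(C=O)cc1OC | starting material
2 | (E)-crotyldiisopinocampheylborane | C/C=C/CB(C1CC2CC(C2(C)C)C1C)C1CC2CC(C2(C)C)C1C (Ipc stereochemistry as named) | starting material (made from commercial trans-2-butene and (−)-Ipc2BOMe)
3 | (1S,2S)-1-(3,4-dimethoxyphenyl)-2-methylbut-3-en-1-ol | C=C[C@H](C)[C@H](O)c1ccc(OC)c(OC)c1 | intermediate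
4 | (1S,2S)-1-(3,4-dimethoxyphenyl)-2-methylbutane-1,4-diol | OCC[C@H](C)[C@H](O)c1ccc(OC)c(OC)c1 | intermediate
5 | (4S,5S)-5-(3,4-dimethoxyphenyl)-4-methyloxolan-2-one | C[C@H]1CC(=O)O[C@@H]1c1ccc(OC)c(OC)c1 | intermediate
6 | (3S,4S,5S)-5-(3,4-dimethoxyphenyl)-3,4-dimethyloxolan-2-one | C[C@@H]1C(=O)O[C@H](c2ccc(OC)c(OC)c2)[C@H]1C | intermediate
7 | 5-bromo-1,2,3-trimethoxybenzene | COc1cc(Br)cc(OC)c1OC | starting material
8 | lactol (3S,4S,5S)-5-(3,4-dimethoxyphenyl)-3,4-dimethyl-2-(3,4,5-trimethoxyphenyl)oxolan-2-ol | C[C@@H]1C(O)(c2cc(OC)c(OC)c(OC)c2)O[C@H](c2ccc(OC)c(OC)c2)[C@H]1C | intermediate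
9 | 5-methoxygalbelgin, (2S,3S,4S,5S)-2-(3,4-dimethoxyphenyl)-3,4-dimethyl-5-(3,4,5-trimethoxyphenyl)tetrahydrofuran | COc1ccc([C@H]2O[C@H](c3cc(OC)c(OC)c(OC)c3)[C@@H](C)[C@@H]2C)cc1OC | target

**Total steps:** 6. **Longest linear sequence:** 6 (from veratraldehyde).

## Three steps most likely to fail
1. **Step 6, the C2 stereochemistry of the reduction.** The silane reduction may give some 2,3-cis isomer.
   - Fallback: reduce lactol **8** with NaBH4 to the 1,4-diol. Then cyclise by ionisation with TMSOTf or p-TsOH, which gives the thermodynamic all-trans THF. Alternatively, cyclise the diol under Mitsunobu conditions, which proceeds with inversion at one carbinol centre.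
2. **Step 4, the 3,4-trans selectivity of the methylation.** The 5-aryl group could compete with the 4-methyl group in directing the alkylation.
   - Fallback: hydrolyse lactone **5** to the hydroxy acid and protect the OH as a TBS ether. Couple the acid to an (S)-4-benzyloxazolidinone and do an Evans NaHMDS/MeI methylation, so the auxiliary controls C3. Then remove the auxiliary and relactonise.
3. **Step 1, the ee and anti selectivity of the crotylation.** The electron-rich aldehyde may give lower selectivity with the Ipc reagent.
   - Fallback: use Ir-catalysed anti-selective crotylation with α-methylallyl acetate. Alternatively, use an Evans syn aldol route followed by a stereochemical correction at the methyl-bearing carbon.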